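Atom numbers used throughout are those of the bicyclic skeleton of the target 12: C1 (prenyl bridgehead), C2, C3, C4 (gem-dimethyl carbon), C5 (acyl bridgehead), O6, C7 (lactone carbonyl), C8 (ketone); C2′ is the side-chain stereocentre.

## Analysis of the target

Target 12 is (1S,3S,5S)-4,4-dimethyl-5-[(2R)-2-methylbutanoyl]-1,3-bis(3-methylbut-2-en-1-yl)-6-oxabicyclo[3.2.1]octane-7,8-dione. Ring A is a cyclohexanone (C1–C2–C3–C4–C5–C8) and ring B a γ-lactone (C1–C7–O6–C5–C8); they share C1, C8 and C5, so the molecule is a furan-2,4-dione whose two fully substituted α-positions are spanned by the chain C2–C3–C4. There are four stereocentres, but the bridgeheads C1 and C5 are tied to each other by the bicycle. Three things must therefore be controlled: the absolute configuration at C3, the face of ring A that carries the lactone bridge (it lies on the face of the C3–H bond, so the C3 prenyl group is equatorial), and the remote C2′ centre, which no ring stereocentre can steer. The hardest bonds are those at C5, which carries O6, the acyl group, C8 and the quaternary C4, and those at the quaternary C1. Sensitive features are the non-enolisable tricarbonyl array (open to retro-Claisen cleavage by nucleophiles), the two trisubstituted alkenes (acid, electrophiles, oxidants) and the C2′–H, the only acidic hydrogen, which strong base can epimerise. Two features invite the strategy. First, C1 and C5 are the two α-carbons of one ketone (C8) and the bridge between them, O6–C7(=O), is CO2: C1 can take up CO2 as an enolate carbon, and C5, the central carbon of a β-diketone, can be joined to the new carboxylate oxygen by oxidation. Second, the segment C2–C3–C4, with the gem-dimethyl carbon C4 and the unsaturated arm on C3, is the C4 stereocentre of (R)-limonene with its isopropenyl group and two ring arms, so a cheap terpene ring can be cut open and closed again in a new way.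

## Retrosynthetic reasoning

12 to 11. The isopropylidene end of the C3 side chain is taken off, leaving an allyl group (cross-metathesis in the forward sense). The cut is made because a second trisubstituted alkene next to C4 would compete for the proton in the cationic ring closure of step 4, whereas a monosubstituted alkene is inert there.

11 to 9 (through 10). The bonds C1–C7 and C5–O6 are cut, which removes the whole O6–C7(=O) bridge as a one-carbon, two-oxygen unit. Both bonds sit at α-carbons of C8, so this single cut removes ring B, the bicyclic strain and both quaternary bridgehead stereocentres. What is left, 9, has one fixed ring stereocentre (C3) and two enolisable centres that need no prior control. The forward reaction has to add the one-carbon electrophile to C1 on the face of the C3–H bond and then close the C5–O6 bond oxidatively.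

9 to 8. The C1–CH2 bond of the C1 prenyl group is cut (alkylation of a dianion with a C5 allylic electrophile). It is made after ring A exists, because a prenyl group at C1 in 7 would offer the cation/enol pair of step 4 a second six-membered closure.

8 to 7. The C4–C5 bond is cut, which opens ring A. This is the most congested C–C bond of the target; forward, a tertiary cation at C4 is made from an isopropenyl group (its CH2 becomes the second methyl group) and is captured by the enol carbon C5.

7 to 4 and 5 (through 6). The C5–C(acyl) bond is cut (crossed Claisen-type acylation). This brings in the C2′ stereocentre from the chiral acid 5 in a β-diketone, where enolisation toward C5 protects it.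

4 to 3 to 1 (through 2). The terminal C=C of the allyl arm goes back to an aldehyde (methylenation), and 3 is the ring-opened form of the terpene epoxide 1. The stereocentre of 1 becomes C3 of 12 and its isopropenyl carbon becomes C4. The aldehyde arm becomes the C3 side chain; the keto arm becomes C2, C1, C8 and C5.

## Alternatives that were turned down

Alternative 1: the textbook route, lactonisation last. Disconnection: the ester bond C7–O6, leading to the hydroxy ester A1. A1 would come from a cyclohexanone β-keto ester by C1 prenylation and C5 hydroxylation. Forward key step: transesterification of the tertiary C5–OH onto the C1 ester. Turned down for three reasons.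
- Ring A needs two independent face selections (prenyl at C1, oxygen at C5) relative to C3. A prenyl electrophile attacks the C1 β-keto ester enolate axially, on the face of the C3–H bond, which puts the ester on the wrong face.
- A1 is a tertiary α-hydroxy-β-diketone next to a β-keto ester. Under the acid or base needed to force a hindered tertiary alcohol onto a hindered quaternary ester, it is open to retro-Claisen cleavage and α-ketol (acyl) shift.
- Ester, prenyl group, hydroxyl group and ring closure are four separate operations where the chosen route needs two.

Alternative 2: biomimetic cation closure onto a preformed lactone. Disconnection: C4–C5 last, from the furan-2,4-dione A2, which carries the prenyl group and the open C2–C3–C4 chain on a quaternary C1 and the acyl group on C5. Forward key step: Markovnikov protonation of the isopropenyl group and capture of the C4 cation by the C5 enol. Turned down for three reasons.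
- C1 of A2 must be set relative to C3 across an acyclic 1,3-relationship with no control element, and each C1 epimer leads to a different C3 epimer of the bicycle.
- The C8 enol oxygen can trap the cation to give a fused dihydropyran, and two prenyl alkenes compete with the isopropenyl group for the proton.
- Building the quaternary C1 of A2 by C-alkylation of a tetronic acid fights O-alkylation.

Alternative 3: radical cyclisation with allyl transfer. Disconnection: C1–C2 and the C3–side-chain bond in one operation, from the tetronic acid A3 (quaternary C5 with the acyl and a 2-methylbut-3-en-2-yl group, prenyl on C1). Forward key step: Mn(OAc)3 oxidation to the C1 radical, 6-endo cyclisation onto the vinyl group, and trapping of the C3 radical from the exo face by an allyl-transfer reagent. This would set C1 and C3 well. Turned down for two reasons.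
- The quaternary C5 of A3 is its only ring stereocentre and has no dependable source. The methyl/ethyl difference at C2′ cannot steer a Claisen or allylation step and there is no chiral-pool origin, so a diastereomer separation would be needed.
- The three-component termination competes with hydrogen abstraction. A prenyl-transfer reagent with its leaving group on the tertiary carbon isomerises, so an allyl group and a later metathesis would be needed anyway.

Key step: step 6

Assumption: 1 is the commercial cis/trans mixture of (+)-limonene 1,2-oxide (4R) and 5 is bought as the (R)-acid; both epoxide isomers of 1 open to the same diol 2.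
Remark on the chemistry: 8 and 9 are β-diketones that exist as enol tautomers and as epimers at the ring α-carbons; these centres are left undefined and become trigonal again in step 6.

## Route

Step 1
Reactants: 1 (+)-limonene 1,2-oxide, (4R)-1-methyl-4-(prop-1-en-2-yl)-7-oxabicyclo[4.1.0]heptane, cis/trans mixture
Product: 3 (3R)-6-oxo-3-(prop-1-en-2-yl)heptanal, via trans-diol 2 (not isolated)
Conditions: H5IO6 (1.2 equiv), THF/H2O, 0 °C → rt
Reagents that add atoms: water, SMILES O
Why: Acid-catalysed opening of the epoxide to the diol 2 and Malaprade glycol cleavage in one flask; the 1,1-disubstituted alkene is inert to periodate, and the stereocentre is untouched and not α to either new carbonyl group.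

Step 2
Reactants: 3 (3R)-6-oxo-3-(prop-1-en-2-yl)heptanal
Product: 4 (5R)-5-(prop-1-en-2-yl)oct-7-en-2-one
Conditions: Ph3PCH3Br (1.05 equiv), KN(SiMe3)2 (1.0 equiv), THF, 0 °C; then 3, −78 → 0 °C
Reagents that add atoms: methyltriphenylphosphonium bromide, SMILES C[P+](c1ccccc1)(c1ccccc1)c1ccccc1.[Br-]
Why: Wittig methylenation; the non-stabilised ylide reacts far faster with the aldehyde than with the methyl ketone at low temperature, and the stereocentre is β to the aldehyde and cannot epimerise.

Step 3
Reactants: 4 (5R)-5-(prop-1-en-2-yl)oct-7-en-2-one; 5 (2R)-2-methylbutanoic acid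
Product: 7 (3R,9R)-3-methyl-9-(prop-1-en-2-yl)dodec-11-ene-4,6-dione, via acid chloride 6 (not isolated)
Conditions: 5, (COCl)2, DMF (cat.), CH2Cl2, 0 °C → rt, evaporate; 4 (2 equiv), LiN(SiMe3)2 (2 equiv), THF, −78 °C; then 6, −78 → 0 °C; 1 M HCl
Reagents that add atoms: none
Why: Crossed Claisen-type C-acylation of the kinetic, methyl-side lithium enolate of 4 with the acid chloride; the second equivalent of enolate takes the acidic C5 proton of 7 and is recovered as 4. At −78 °C acylation should outrun ketene formation from 6, so C2′ keeps its (R) configuration, and in 7 it is protected by enolisation toward C5.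

Step 4
Reactants: 7 (3R,9R)-3-methyl-9-(prop-1-en-2-yl)dodec-11-ene-4,6-dione
Product: 8 (4R)-3,3-dimethyl-2-[(2R)-2-methylbutanoyl]-4-(prop-2-en-1-yl)cyclohexan-1-one
Conditions: SnCl4 (1.1 equiv), CH2Cl2, −78 → 0 °C; aq. NaHCO3
Reagents that add atoms: none
Why: Lewis-acid-promoted cation–enol cyclisation of an olefinic β-dicarbonyl compound (the polar counterpart of the Conia-ene reaction): Markovnikov protonation of the 1,1-disubstituted alkene gives the tertiary C4 cation, which the tin-bound enol captures at C5 in a six-membered chair closure, the CH2 terminus becoming the second C4 methyl group. The monosubstituted allyl group is not protonated and O-alkylation is reversible under the acid; in the closing chair the C3–H bond is gauche to the empty orbital at C4, which holds back hydride shift and elimination, so C3 should keep its configuration.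

Step 5
Reactants: 8 (4R)-3,3-dimethyl-2-[(2R)-2-methylbutanoyl]-4-(prop-2-en-1-yl)cyclohexan-1-one
Product: 9 (4S)-3,3-dimethyl-2-[(2R)-2-methylbutanoyl]-6-(3-methylbut-2-en-1-yl)-4-(prop-2-en-1-yl)cyclohexan-1-one
Conditions: LiN(i-Pr)2 (2.2 equiv), THF, −78 → 0 °C; 1-bromo-3-methylbut-2-ene (1.05 equiv), −78 → −20 °C; 1 M HCl
Reagents that add atoms: 1-bromo-3-methylbut-2-ene, SMILES CC(C)=CCBr
Why: γ-Alkylation of a β-diketone dianion: the second deprotonation takes the ring CH2 (C1) rather than the side-chain methine, and the more basic terminus is alkylated. The new centre is epimerisable and needs no control; the change of descriptor at C3 from 8 to 9 is a matter of CIP priority only.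

Step 6
Reactants: 9 (4S)-3,3-dimethyl-2-[(2R)-2-methylbutanoyl]-6-(3-methylbut-2-en-1-yl)-4-(prop-2-en-1-yl)cyclohexan-1-one
Product: 11 (1S,3S,5S)-4,4-dimethyl-5-[(2R)-2-methylbutanoyl]-1-(3-methylbut-2-en-1-yl)-3-(prop-2-en-1-yl)-6-oxabicyclo[3.2.1]octane-7,8-dione, via dilithium carboxylate 10 (not isolated)
Conditions: LiN(i-Pr)2 (2.2 equiv), THF, −78 → −20 °C; CO2 (gas), −78 °C; then PhI(OAc)2 (1.3 equiv), −78 → 0 °C
Reagents that add atoms: carbon dioxide, SMILES O=C=O
Why: Two equivalents of base give the ring dienolate of 9 (trigonal C1 and C5), whose more basic terminus C1 adds to CO2 as in the γ-carboxylation of β-diketone dianions; the remaining diketonate then attacks PhI(OAc)2 and the neighbouring carboxylate displaces iodobenzene from C5, the known trivalent-iodine lactonisation of diketo acids at the carbon between the two carbonyl groups. Ring B is closed by a 5-exo-tet attack of the carboxylate oxygen at C5 (iodobenzene leaves outside the new ring, equivalently an SN2′ attack on the O-bound iodine enolate), and this closure completes the bicyclo[3.2.1] skeleton. C1 is set by axial attack of CO2 on the half-chair dienolate that keeps the C3 allyl group pseudo-equatorial, that is on the face of the C3–H bond (1,3-control by torsional steering toward the chair). C5 is set by the tether alone, because the C1 carboxylate can reach only its own face of the trigonal C5, which leaves the acyl group equatorial. Since C1 and C5 are both planarised, all epimers and tautomers of 9 converge on one product, and a minor C1 carboxylate epimer would have to close with the allyl group axial over the lactone and should lag behind. The step needs deprotonation at the ring C1–H and not at C2′–H: the exocyclic dienolate from C2′–H removal is forced out of plane by A(1,3) strain between its methyl or ethyl group and the C4 methyl groups, so C2′ should keep its configuration. It also needs the oxidant to take the enolate and not the three C=C bonds, which the far higher nucleophilicity of the diketonate secures under these non-acidic conditions.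

Step 7
Reactants: 11 (1S,3S,5S)-4,4-dimethyl-5-[(2R)-2-methylbutanoyl]-1-(3-methylbut-2-en-1-yl)-3-(prop-2-en-1-yl)-6-oxabicyclo[3.2.1]octane-7,8-dione
Product: 12 (1S,3S,5S)-4,4-dimethyl-5-[(2R)-2-methylbutanoyl]-1,3-bis(3-methylbut-2-en-1-yl)-6-oxabicyclo[3.2.1]octane-7,8-dione
Conditions: second-generation Grubbs catalyst RuCl2(=CHPh)(PCy3)(H2IMes) (5 mol%), 2-methylbut-2-ene/CH2Cl2, 40 °C
Reagents that add atoms: 2-methylbut-2-ene, SMILES CC=C(C)C
Why: Olefin cross-metathesis of the monosubstituted allyl group with a trisubstituted partner, the usual way to turn allyl into prenyl on hindered polycarbonyl frameworks; the C1 prenyl group and the product alkene are trisubstituted and inert, and no stereocentre is touched.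

## Compound list

1 | (+)-limonene 1,2-oxide, (4R)-1-methyl-4-(prop-1-en-2-yl)-7-oxabicyclo[4.1.0]heptane, cis/trans mixture at the epoxide | CC12OC1C[C@@H](CC2)C(C)=C | starting material
2 | (4R)-1-methyl-4-(prop-1-en-2-yl)cyclohexane-1,2-diol, trans-diol | CC1(O)C(O)C[C@@H](CC1)C(C)=C | intermediate (not isolated)
3 | (3R)-6-oxo-3-(prop-1-en-2-yl)heptanal | O=CC[C@@H](CCC(C)=O)C(C)=C | intermediate
4 | (5R)-5-(prop-1-en-2-yl)oct-7-en-2-one | C=CC[C@@H](CCC(C)=O)C(C)=C | intermediate
5 | (2R)-2-methylbutanoic acid | CC[C@@H](C)C(=O)O | starting material
6 | (2R)-2-methylbutanoyl chloride | CC[C@@H](C)C(=O)Cl | intermediate (not isolated)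
7 | (3R,9R)-3-methyl-9-(prop-1-en-2-yl)dodec-11-ene-4,6-dione | CC[C@@H](C)C(=O)CC(=O)CC[C@H](CC=C)C(C)=C | intermediate
8 | (4R)-3,3-dimethyl-2-[(2R)-2-methylbutanoyl]-4-(prop-2-en-1-yl)cyclohexan-1-one, enol/keto mixture, C2 undefined | CC[C@@H](C)C(=O)C1C(=O)CC[C@H](CC=C)C1(C)C | intermediate
9 | (4S)-3,3-dimethyl-2-[(2R)-2-methylbutanoyl]-6-(3-methylbut-2-en-1-yl)-4-(prop-2-en-1-yl)cyclohexan-1-one, C2 and C6 undefined | CC[C@@H](C)C(=O)C1C(=O)C(CC=C(C)C)C[C@H](CC=C)C1(C)C | intermediate
10 | (1S,5S)-4,4-dimethyl-3-[(2R)-2-methylbutanoyl]-1-(3-methylbut-2-en-1-yl)-2-oxo-5-(prop-2-en-1-yl)cyclohexane-1-carboxylic acid, formed as its dilithium salt | CC[C@@H](C)C(=O)C1C(=O)[C@@](CC=C(C)C)(C(=O)O)C[C@H](CC=C)C1(C)C | intermediate (not isolated)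
11 | (1S,3S,5S)-4,4-dimethyl-5-[(2R)-2-methylbutanoyl]-1-(3-methylbut-2-en-1-yl)-3-(prop-2-en-1-yl)-6-oxabicyclo[3.2.1]octane-7,8-dione | CC[C@@H](C)C(=O)[C@@]12OC(=O)[C@@](CC=C(C)C)(C[C@H](CC=C)C1(C)C)C2=O | intermediate
12 | (1S,3S,5S)-4,4-dimethyl-5-[(2R)-2-methylbutanoyl]-1,3-bis(3-methylbut-2-en-1-yl)-6-oxabicyclo[3.2.1]octane-7,8-dione (CNP0306710.1) | CC[C@@H](C)C(=O)[C@@]12OC(=O)[C@@](CC=C(C)C)(C[C@H](CC=C(C)C)C1(C)C)C2=O | target

## Step count and least certain steps

Total step count: 7. Longest linear sequence: 7 steps (1 → 3 → 4 → 7 → 8 → 9 → 11 → 12); 5 enters at step 3 without a step of its own.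

Step 6 (key step). The most likely failure is slow C–O closure at the neopentyl, fully substituted C5. Intermolecular acetoxylation of the iodine-bound enolate, or loss of CO2 from the hindered C1 carboxylate on work-up, would then take over. A second worry is partial deprotonation at C2′ (erosion of that centre) and incomplete face selection at C1.

The fallback sets out from 9 and returns at 11; it makes the C5–O bond first and delivers C7 from that oxygen. The potassium enolate of 9 (KN(SiMe3)2, 1 equiv, THF, −78 °C) is hydroxylated at C5 with 2-(phenylsulfonyl)-3-phenyloxaziridine to give (2S,4S)-2-hydroxy-3,3-dimethyl-2-[(2R)-2-methylbutanoyl]-6-(3-methylbut-2-en-1-yl)-4-(prop-2-en-1-yl)cyclohexan-1-one F1; attack should be axial, on the face of the C3–H bond and anti to the axial C4 methyl group. Its potassium alkoxide (KH) is trapped with methyl chloroformate as methyl (1S,3S)-2,2-dimethyl-1-[(2R)-2-methylbutanoyl]-5-(3-methylbut-2-en-1-yl)-6-oxo-3-(prop-2-en-1-yl)cyclohexyl carbonate F2. LiN(SiMe3)2 (THF, −78 → 0 °C) then forms the C1 enolate, which attacks the carbonate carbonyl from the only face the tether allows (Dieckmann-type C-acylation), expels methoxide and gives 11.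

Step 4. The tertiary C4 cation sits next to the C3 methine. Loss of that proton (to the tetrasubstituted alkene and back), or a 1,2-hydride shift followed by five-membered closure, would erode the configuration at C3 or give a cyclopentanone; kinetic O-alkylation to a dihydropyran may also persist.

The fallback sets out from 7 and returns at 8 and avoids any cation. Diazo transfer (4-acetamidobenzenesulfonyl azide, Et3N, MeCN) gives (3R,9R)-5-diazo-3-methyl-9-(prop-1-en-2-yl)dodec-11-ene-4,6-dione F3. Cu(acac)2 or Rh2(OAc)4 (benzene, 80 °C) brings about intramolecular cyclopropanation of the 1,1-disubstituted alkene to (5R)-6-methyl-1-[(2R)-2-methylbutanoyl]-5-(prop-2-en-1-yl)bicyclo[4.1.0]heptan-2-one F4. Li in liquid NH3/THF (−78 °C) cleaves the cyclopropane bond to the CH2 carbon, the one aligned with the ring carbonyl; that carbon becomes the second C4 methyl group and the enolate of 8 is returned.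

Step 3. The basic enolate may convert 6 into its ketene (erosion of C2′); O-acylation, double acylation and incomplete methyl-versus-methylene selectivity in the enolisation of 4 are further risks.

The fallback sets out from 4 and 5 (through 6) and returns at 7; it replaces acylation by aldol addition and oxidation. 6 is treated with N,O-dimethylhydroxylamine hydrochloride and pyridine to give (2R)-N-methoxy-N,2-dimethylbutanamide F5, which LiAlH4 (THF, −78 °C) reduces to (2R)-2-methylbutanal F6. Addition of the kinetic lithium enolate of 4 (1:1, −78 °C) gives (3R,9R)-4-hydroxy-3-methyl-9-(prop-1-en-2-yl)dodec-11-en-6-one F7 as a mixture at the carbinol carbon. Dess–Martin periodinane oxidises F7 to 7.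

## Further compounds

F1 | step 6 | (2S,4S)-2-hydroxy-3,3-dimethyl-2-[(2R)-2-methylbutanoyl]-6-(3-methylbut-2-en-1-yl)-4-(prop-2-en-1-yl)cyclohexan-1-one | CC[C@@H](C)C(=O)[C@]1(O)C(=O)C(CC=C(C)C)C[C@H](CC=C)C1(C)C
F2 | step 6 | methyl (1S,3S)-2,2-dimethyl-1-[(2R)-2-methylbutanoyl]-5-(3-methylbut-2-en-1-yl)-6-oxo-3-(prop-2-en-1-yl)cyclohexyl carbonate | CC[C@@H](C)C(=O)[C@]1(OC(=O)OC)C(=O)C(CC=C(C)C)C[C@H](CC=C)C1(C)C
F3 | step 4 | (3R,9R)-5-diazo-3-methyl-9-(prop-1-en-2-yl)dodec-11-ene-4,6-dione | CC[C@@H](C)C(=O)C(=[N+]=[N-])C(=O)CC[C@H](CC=C)C(C)=C
F4 | step 4 | (5R)-6-methyl-1-[(2R)-2-methylbutanoyl]-5-(prop-2-en-1-yl)bicyclo[4.1.0]heptan-2-one, mixture at C1/C6 | CC[C@@H](C)C(=O)C12CC1(C)[C@@H](CC=C)CCC2=O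
F5 | step 3 | (2R)-N-methoxy-N,2-dimethylbutanamide | CC[C@@H](C)C(=O)N(C)OC
F6 | step 3 | (2R)-2-methylbutanal | CC[C@@H](C)C=O
F7 | step 3 | (3R,9R)-4-hydroxy-3-methyl-9-(prop-1-en-2-yl)dodec-11-en-6-one, mixture at C4 | CC[C@@H](C)C(O)CC(=O)CC[C@H](CC=C)C(C)=C
A1 | alternative 1 | methyl (1S,3S,5S)-3-hydroxy-4,4-dimethyl-3-[(2R)-2-methylbutanoyl]-1,5-bis(3-methylbut-2-en-1-yl)-2-oxocyclohexane-1-carboxylate | CC[C@@H](C)C(=O)[C@]1(O)C(=O)[C@@](CC=C(C)C)(C(=O)OC)C[C@H](CC=C(C)C)C1(C)C
A2 | alternative 2 | (3S)-5-[(2R)-2-methylbutanoyl]-3-(3-methylbut-2-en-1-yl)-3-[(2S)-5-methyl-2-(prop-1-en-2-yl)hex-4-en-1-yl]oxolane-2,4-dione | CC[C@@H](C)C(=O)C1OC(=O)[C@@](CC=C(C)C)(C[C@H](CC=C(C)C)C(C)=C)C1=O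
A3 | alternative 3 | (5R)-4-hydroxy-5-(2-methylbut-3-en-2-yl)-5-[(2R)-2-methylbutanoyl]-3-(3-methylbut-2-en-1-yl)furan-2(5H)-one | CC[C@@H](C)C(=O)[C@@]1(OC(=O)C(CC=C(C)C)=C1O)C(C)(C)C=C
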